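The pyran-2-one ring is closed last, by disconnecting the lactone O1–C2 bond and the C3=C4 double bond. The feature exploited is that the lactone atoms O1, C2, C3 and C4 are attached through C4a, which sits between the oxygenated C5 and C8a. The ring-opened precursor, a 4-O-alkyl-2,6-dihydroxybenzaldehyde carrying the complete acetonide-protected side chain, therefore has two equivalent ortho hydroxyls. (Triphenylphosphoranylidene)ketene acylates one of them, and the acyl ylide formed olefinates the formyl group in the same flask. This gives the coumarin ring and leaves the other hydroxyl as the free 5-OH. Both stereocentres are bought with L-tartrate.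

Key step: step 13

Remark: the (4R,5R) acetonide of L-tartrate already has the spatial arrangement of C9/C10; the descriptors become (9S,10R) only through changed CIP priorities, no bond at either centre is broken in the route, and the hindered tertiary C11 hydroxyl is carried unprotected.

Step 1
Reactants: 1 geraniol
Product: 2 tert-butyl{[(2E)-3,7-dimethylocta-2,6-dien-1-yl]oxy}diphenylsilane
Conditions: TBDPSCl, imidazole, CH2Cl2, 0 °C → rt
Reagents that add atoms: tert-butyl(chloro)diphenylsilane, CC(C)(C)[Si](Cl)(c1ccccc1)c1ccccc1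
Why: Imidazole-promoted silylation of a primary allylic alcohol gives a silyl ether that should survive peracid, periodic acid, butyllithium and zirconium hydride and be removable with fluoride.

Step 2
Reactants: 2 tert-butyl{[(2E)-3,7-dimethylocta-2,6-dien-1-yl]oxy}diphenylsilane
Product: 3 tert-butyl{[(2E)-5-(3,3-dimethyloxiran-2-yl)-3-methylpent-2-en-1-yl]oxy}diphenylsilane (racemic at the oxirane CH)
Conditions: mCPBA (1.0 equiv), CH2Cl2, −20 → 0 °C
Reagents that add atoms: 3-chloroperoxybenzoic acid, O=C(OO)c1cccc(Cl)c1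
Why: Prilezhaev epoxidation should favour the remote, more electron-rich 6,7-alkene because the 2,3-alkene is deactivated by the allylic silyloxy group; the epoxide stereocentre is irrelevant since it is cleaved next.

Step 3
Reactants: 3 tert-butyl{[(2E)-5-(3,3-dimethyloxiran-2-yl)-3-methylpent-2-en-1-yl]oxy}diphenylsilane
Product: 4 (4E)-6-[(tert-butyldiphenylsilyl)oxy]-4-methylhex-4-enal
Conditions: H5IO6, THF–H2O, 0 °C
Reagents that add atoms: none
Why: Periodic acid opens the epoxide at its tertiary carbon to the glycol and cleaves it (Malaprade-type glycol cleavage), removing the isopropylidene terminus as acetone and leaving the (E)-alkene untouched.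

Step 4
Reactants: 4 (4E)-6-[(tert-butyldiphenylsilyl)oxy]-4-methylhex-4-enal
Product: 5 tert-butyl{[(2E)-3-methylhept-2-en-6-yn-1-yl]oxy}diphenylsilane
Conditions: dimethyl (1-diazo-2-oxopropyl)phosphonate, K2CO3, MeOH, 0 °C → rt
Reagents that add atoms: dimethyl (1-diazo-2-oxopropyl)phosphonate, COP(=O)(OC)C(=[N+]=[N-])C(C)=O
Why: Seyferth–Gilbert homologation in its Ohira–Bestmann form converts an enolisable aldehyde into the terminal alkyne under carbonate/methanol conditions that the silyl ether tolerates.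

Step 5
Reactants: 5 tert-butyl{[(2E)-3-methylhept-2-en-6-yn-1-yl]oxy}diphenylsilane
Product: 7 tert-butyl{[(2E)-3-methyloct-2-en-6-yn-1-yl]oxy}diphenylsilane, via lithium acetylide 6 (not isolated)
Conditions: n-BuLi, THF, −78 °C; MeI, −78 °C → rt
Reagents that add atoms: iodomethane, CI
Why: Deprotonation of the terminal alkyne and SN2 methylation of the acetylide installs the carbon that becomes the C7 methyl group.

Step 6
Reactants: 7 tert-butyl{[(2E)-3-methyloct-2-en-6-yn-1-yl]oxy}diphenylsilane
Product: 9 {[(2E,6E)-7-bromo-3-methylocta-2,6-dien-1-yl]oxy}(tert-butyl)diphenylsilane, via alkenylzirconocene 8 (not isolated)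
Conditions: Cp2Zr(H)Cl (2.2 equiv), THF, 50 °C; then NBS, 0 °C
Reagents that add atoms: N-bromosuccinimide, O=C1CCC(=O)N1Br
Why: Hydrozirconation with the Schwartz reagent is a syn addition that, with excess reagent and gentle heating, should equilibrate to put zirconium on the less hindered methyl-bearing carbon, and bromodezirconation proceeds with retention to fix the (6E) geometry.

Step 7
Reactants: 10 dimethyl (4R,5R)-2,2-dimethyl-1,3-dioxolane-4,5-dicarboxylate
Product: 11 methyl (4R,5S)-5-(hydroxymethyl)-2,2-dimethyl-1,3-dioxolane-4-carboxylate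
Conditions: NaBH4 (0.55 equiv), MeOH, 0 °C
Reagents that add atoms: none
Why: Borohydride reduction of an α-alkoxy-activated ester with sub-stoichiometric hydride should stop mainly after one ester, and because the diester is C2-symmetric either ester gives the same product, with recovered diester recycled and the over-reduced diol separated.

Step 8
Reactants: 11 methyl (4R,5S)-5-(hydroxymethyl)-2,2-dimethyl-1,3-dioxolane-4-carboxylate
Product: 12 2-[(4R,5S)-5-(hydroxymethyl)-2,2-dimethyl-1,3-dioxolan-4-yl]propan-2-ol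
Conditions: MeMgBr (4 equiv), THF, 0 °C → rt; aq NH4Cl
Reagents that add atoms: methylmagnesium bromide, C[Mg]Br
Why: Double Grignard addition to the ester, after the first equivalent deprotonates the hydroxyl, builds the tertiary carbinol (C11) without touching the C–O bonds of the stereocentres.

Step 9
Reactants: 12 2-[(4R,5S)-5-(hydroxymethyl)-2,2-dimethyl-1,3-dioxolan-4-yl]propan-2-ol
Product: 13 2-[(4R,5R)-5-(iodomethyl)-2,2-dimethyl-1,3-dioxolan-4-yl]propan-2-ol
Conditions: I2, PPh3, imidazole, toluene, rt → 60 °C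
Reagents that add atoms: iodine, II
Why: In this Garegg–Samuelsson (Appel-type) iodination only the primary hydroxyl forms an alkoxyphosphonium ion that iodide can displace, the tertiary alcohol being too hindered to react.

Step 10
Reactants: 9 {[(2E,6E)-7-bromo-3-methylocta-2,6-dien-1-yl]oxy}(tert-butyl)diphenylsilane; 13 2-[(4R,5R)-5-(iodomethyl)-2,2-dimethyl-1,3-dioxolan-4-yl]propan-2-ol
Product: 14 2-[(4R,5S)-5-{(2E,6E)-8-[(tert-butyldiphenylsilyl)oxy]-2,6-dimethylocta-2,6-dien-1-yl}-2,2-dimethyl-1,3-dioxolan-4-yl]propan-2-ol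
Conditions: NiI2·xH2O (10 mol %), 4,4′-di-tert-butyl-2,2′-bipyridine (10 mol %), Mn powder (3 equiv), NaI (25 mol %), pyridine (10 mol %), DMPU, 40 °C; 13 in 1.5-fold excess
Reagents that add atoms: none
Why: Nickel-catalysed reductive cross-electrophile coupling joins C7 to C8: the alkenyl bromide adds to nickel with retention of geometry, the iodide enters as a primary alkyl radical that does not expel the β-oxygen, and manganese in place of zinc avoids a β-alkoxy organometallic, while free hydroxyl, silyl ether and acetonide are tolerated.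

Step 11
Reactants: 14 2-[(4R,5S)-5-{(2E,6E)-8-[(tert-butyldiphenylsilyl)oxy]-2,6-dimethylocta-2,6-dien-1-yl}-2,2-dimethyl-1,3-dioxolan-4-yl]propan-2-ol
Product: 15 (2E,6E)-8-[(4S,5R)-5-(2-hydroxypropan-2-yl)-2,2-dimethyl-1,3-dioxolan-4-yl]-3,7-dimethylocta-2,6-dien-1-ol
Conditions: TBAF, THF, 0 °C → rt
Reagents that add atoms: none
Why: Fluoride cleaves the Si–O bond and frees the primary allylic alcohol without affecting the acetonide or the tertiary alcohol.

Step 12
Reactants: 15 (2E,6E)-8-[(4S,5R)-5-(2-hydroxypropan-2-yl)-2,2-dimethyl-1,3-dioxolan-4-yl]-3,7-dimethylocta-2,6-dien-1-ol; 16 2,4,6-trihydroxybenzaldehyde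
Product: 17 2,6-dihydroxy-4-{[(2E,6E)-8-[(4S,5R)-5-(2-hydroxypropan-2-yl)-2,2-dimethyl-1,3-dioxolan-4-yl]-3,7-dimethylocta-2,6-dien-1-yl]oxy}benzaldehyde
Conditions: PPh3, DIAD, THF, 0 °C → rt; 16 in 1.5-fold excess
Reagents that add atoms: none
Why: In this Mitsunobu etherification only the primary allylic alcohol is activated (the tertiary one is inert) and it should be displaced by the phenoxide of the 4-OH, the most acidic and least hindered of the three because it is para to the formyl group and not chelated, with excess phenol suppressing dialkylation.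

Step 13
Reactants: 17 2,6-dihydroxy-4-{[(2E,6E)-8-[(4S,5R)-5-(2-hydroxypropan-2-yl)-2,2-dimethyl-1,3-dioxolan-4-yl]-3,7-dimethylocta-2,6-dien-1-yl]oxy}benzaldehyde; 18 (triphenylphosphoranylidene)ketene
Product: 21 5-hydroxy-7-{[(2E,6E)-8-[(4S,5R)-5-(2-hydroxypropan-2-yl)-2,2-dimethyl-1,3-dioxolan-4-yl]-3,7-dimethylocta-2,6-dien-1-yl]oxy}-2H-chromen-2-one, via acyl ylide 19 (not isolated), via oxaphosphetane 20 (not isolated)
Conditions: 18 (1.05 equiv), toluene, rt → 80 °C
Reagents that add atoms: none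
Why: A phenolic O–H adds across the C=C of the cumulated ylide to give the aryl (triphenylphosphoranylidene)acetate 19 (O1–C2 bond), whose ylide carbon then attacks the neighbouring formyl carbon and, through oxaphosphetane 20, expels Ph3PO to form the C3=C4 bond. This is the established conversion of salicylaldehydes into coumarins with the Bestmann ylide, that is, O-acylation followed by intramolecular Wittig olefination. The pyranone ring closes in a 6-exo-trig mode (ylide carbon onto the exocyclic C=O), and the ring itself enforces the cis alkene, so neither isomerisation nor forcing temperature is needed. No stereocentre is created, and the acetonide-held C9 and C10 centres are spectators. The only selectivity required is acylation of a single phenol: 5-OH versus 7-OR regiochemistry is settled by the mirror symmetry of 17, one equivalent of 18 limits acylation to one hydroxyl, and the hindered, weakly acidic C11 alcohol should not compete with a phenol for the ylide. The neutral conditions lie well below the onset of aromatic Claisen rearrangement, so the allyl aryl ether, both alkenes and the acetonide should survive.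

Step 14
Reactants: 21 5-hydroxy-7-{[(2E,6E)-8-[(4S,5R)-5-(2-hydroxypropan-2-yl)-2,2-dimethyl-1,3-dioxolan-4-yl]-3,7-dimethylocta-2,6-dien-1-yl]oxy}-2H-chromen-2-one
Product: 22 5-hydroxy-7-{[(2E,6E,9S,10R)-9,10,11-trihydroxy-3,7,11-trimethyldodeca-2,6-dien-1-yl]oxy}-2H-chromen-2-one
Conditions: AcOH–H2O–THF (3:1:1), 45 °C
Reagents that add atoms: none
Why: Acid-catalysed hydrolysis of the isopropylidene ketal in weak aqueous acid releases the 9,10-diol with cleavage only at the ketal carbon, so both configurations are kept, and the acid is too weak to ionise the allyl aryl ether or protonate the trisubstituted alkenes.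

Compound list
1 | geraniol, (2E)-3,7-dimethylocta-2,6-dien-1-ol | CC(C)=CCC/C(C)=C/CO | starting material
2 | tert-butyl{[(2E)-3,7-dimethylocta-2,6-dien-1-yl]oxy}diphenylsilane | CC(C)=CCC/C(C)=C/CO[Si](c1ccccc1)(c1ccccc1)C(C)(C)C | intermediate
3 | tert-butyl{[(2E)-5-(3,3-dimethyloxiran-2-yl)-3-methylpent-2-en-1-yl]oxy}diphenylsilane, racemic at the oxirane CH | CC1(C)OC1CC/C(C)=C/CO[Si](c1ccccc1)(c1ccccc1)C(C)(C)C | intermediate
4 | (4E)-6-[(tert-butyldiphenylsilyl)oxy]-4-methylhex-4-enal | O=CCC/C(C)=C/CO[Si](c1ccccc1)(c1ccccc1)C(C)(C)C | intermediate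
5 | tert-butyl{[(2E)-3-methylhept-2-en-6-yn-1-yl]oxy}diphenylsilane | C#CCC/C(C)=C/CO[Si](c1ccccc1)(c1ccccc1)C(C)(C)C | intermediate
6 | lithium acetylide of 5, {(5E)-7-[(tert-butyldiphenylsilyl)oxy]-5-methylhept-5-en-1-yn-1-yl}lithium | [Li]C#CCC/C(C)=C/CO[Si](c1ccccc1)(c1ccccc1)C(C)(C)C | intermediate
7 | tert-butyl{[(2E)-3-methyloct-2-en-6-yn-1-yl]oxy}diphenylsilane | CC#CCC/C(C)=C/CO[Si](c1ccccc1)(c1ccccc1)C(C)(C)C | intermediate
8 | chlorobis(cyclopentadienyl){(2E,6E)-8-[(tert-butyldiphenylsilyl)oxy]-6-methylocta-2,6-dien-2-yl}zirconium (Cp drawn σ-bonded) | C/C(=C\CC/C(C)=C/CO[Si](c1ccccc1)(c1ccccc1)C(C)(C)C)[Zr](Cl)(C1C=CC=C1)C1C=CC=C1 | intermediate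
9 | {[(2E,6E)-7-bromo-3-methylocta-2,6-dien-1-yl]oxy}(tert-butyl)diphenylsilane | C/C(Br)=C\CC/C(C)=C/CO[Si](c1ccccc1)(c1ccccc1)C(C)(C)C | intermediate
10 | dimethyl (4R,5R)-2,2-dimethyl-1,3-dioxolane-4,5-dicarboxylate (dimethyl 2,3-O-isopropylidene-L-tartrate) | COC(=O)[C@@H]1OC(C)(C)O[C@H]1C(=O)OC | starting material
11 | methyl (4R,5S)-5-(hydroxymethyl)-2,2-dimethyl-1,3-dioxolane-4-carboxylate | OC[C@@H]1OC(C)(C)O[C@H]1C(=O)OC | intermediate
12 | 2-[(4R,5S)-5-(hydroxymethyl)-2,2-dimethyl-1,3-dioxolan-4-yl]propan-2-ol | OC[C@@H]1OC(C)(C)O[C@H]1C(C)(C)O | intermediate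
13 | 2-[(4R,5R)-5-(iodomethyl)-2,2-dimethyl-1,3-dioxolan-4-yl]propan-2-ol | IC[C@@H]1OC(C)(C)O[C@H]1C(C)(C)O | intermediate
14 | 2-[(4R,5S)-5-{(2E,6E)-8-[(tert-butyldiphenylsilyl)oxy]-2,6-dimethylocta-2,6-dien-1-yl}-2,2-dimethyl-1,3-dioxolan-4-yl]propan-2-ol | C/C(=C\CO[Si](c1ccccc1)(c1ccccc1)C(C)(C)C)CC/C=C(\C)C[C@@H]1OC(C)(C)O[C@H]1C(C)(C)O | intermediate
15 | (2E,6E)-8-[(4S,5R)-5-(2-hydroxypropan-2-yl)-2,2-dimethyl-1,3-dioxolan-4-yl]-3,7-dimethylocta-2,6-dien-1-ol | C/C(=C\CO)CC/C=C(\C)C[C@@H]1OC(C)(C)O[C@H]1C(C)(C)O | intermediate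
16 | 2,4,6-trihydroxybenzaldehyde | O=Cc1c(O)cc(O)cc1O | starting material
17 | 2,6-dihydroxy-4-{[(2E,6E)-8-[(4S,5R)-5-(2-hydroxypropan-2-yl)-2,2-dimethyl-1,3-dioxolan-4-yl]-3,7-dimethylocta-2,6-dien-1-yl]oxy}benzaldehyde | C/C(=C\COc1cc(O)c(C=O)c(O)c1)CC/C=C(\C)C[C@@H]1OC(C)(C)O[C@H]1C(C)(C)O | intermediate
18 | (triphenylphosphoranylidene)ketene | O=C=C=P(c1ccccc1)(c1ccccc1)c1ccccc1 | starting material
19 | 2-formyl-3-hydroxy-5-(side-chain-oxy)phenyl (triphenylphosphoranylidene)acetate, side chain as in 17 | C/C(=C\COc1cc(O)c(C=O)c(OC(=O)C=P(c2ccccc2)(c2ccccc2)c2ccccc2)c1)CC/C=C(\C)C[C@@H]1OC(C)(C)O[C@H]1C(C)(C)O | intermediate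
20 | cis-fused 1,2-oxaphosphetane across C3–C4 of the 3,4-dihydrocoumarin (P,P,P-triphenyl), side chain as in 17, C3/C4 configuration not defined | C/C(=C\COc1cc(O)c2c(c1)OC(=O)C1C2OP1(c1ccccc1)(c1ccccc1)c1ccccc1)CC/C=C(\C)C[C@@H]1OC(C)(C)O[C@H]1C(C)(C)O | intermediate
21 | 5-hydroxy-7-{[(2E,6E)-8-[(4S,5R)-5-(2-hydroxypropan-2-yl)-2,2-dimethyl-1,3-dioxolan-4-yl]-3,7-dimethylocta-2,6-dien-1-yl]oxy}-2H-chromen-2-one | C/C(=C\COc1cc(O)c2ccc(=O)oc2c1)CC/C=C(\C)C[C@@H]1OC(C)(C)O[C@H]1C(C)(C)O | intermediate
22 | 5-hydroxy-7-{[(2E,6E,9S,10R)-9,10,11-trihydroxy-3,7,11-trimethyldodeca-2,6-dien-1-yl]oxy}-2H-chromen-2-one | C/C(=C\COc1cc(O)c2ccc(=O)oc2c1)CC/C=C(\C)C[C@H](O)[C@@H](O)C(C)(C)O | target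

Total steps: 14 (steps 1–6 alkenyl bromide, steps 7–9 iodide, steps 10–14 union and completion).
Longest linear sequence: 11 steps (steps 1–6, then 10–14).

Steps most likely to fail

Step 13. After the first acylation the remaining acidic phenol may protonate the ester ylide to a phosphonium phenoxide, which would slow olefination of an electron-rich aldehyde, and any excess reagent would acylate the second phenol. The fallback makes the same two bonds in two separately controllable operations and sets out from 17. Carbodiimide esterification of one phenol with (diethoxyphosphoryl)acetic acid (EDC, cat. DMAP, CH2Cl2, 0 °C) should give the 2-formyl-3-hydroxy-5-(side-chain-oxy)phenyl (diethoxyphosphoryl)acetate F1. Lithium chloride and DBU in acetonitrile at room temperature (Masamune–Roush conditions) then trigger the intramolecular Horner–Wadsworth–Emmons reaction, and the route is rejoined at 21.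

Step 10. Hydrodehalogenation or homodimerisation of either halide may outrun cross-coupling at the hindered 1-methylalkenyl–nickel centre. The fallback is a polar, copper-catalysed alkylation that sets out from 12 and 9. Triflation of the primary hydroxyl of 12, followed in the same flask by silylation of the tertiary one (Tf2O, 2,6-lutidine, CH2Cl2, −78 °C; then TMSOTf), should give [(4S,5R)-2,2-dimethyl-5-{2-[(trimethylsilyl)oxy]propan-2-yl}-1,3-dioxolan-4-yl]methyl trifluoromethanesulfonate F2. Bromine–lithium exchange on 9 (t-BuLi, Et2O, −78 °C) gives the alkenyllithium F3 with retention, and MgBr2·OEt2 converts it into the alkenylmagnesium bromide F4. This displaces the primary triflate under copper catalysis (CuBr·SMe2 10 mol %, Et2O–THF, −30 → 0 °C) to give the bis-silyl ether F5. TBAF in THF removes both silyl groups, and the route is rejoined at 15.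

Step 12. Regiocontrol may be lost through alkylation of an ortho hydroxyl or dialkylation, and the betaine may turn over poorly with this very acidic phenol. The fallback sets out from 15. Appel bromination of the primary allylic alcohol (CBr4, PPh3, CH2Cl2, 0 °C) should give the allylic bromide F6. It alkylates the monophenoxide of 16 at the 4-oxygen in a Williamson etherification (KHCO3, DMF, 0 °C → rt, 16 in excess), and the route is rejoined at 17.

Further compounds
F1 | step 13 | 2-formyl-3-hydroxy-5-{[(2E,6E)-8-[(4S,5R)-5-(2-hydroxypropan-2-yl)-2,2-dimethyl-1,3-dioxolan-4-yl]-3,7-dimethylocta-2,6-dien-1-yl]oxy}phenyl (diethoxyphosphoryl)acetate | C/C(=C\COc1cc(O)c(C=O)c(OC(=O)CP(=O)(OCC)OCC)c1)CC/C=C(\C)C[C@@H]1OC(C)(C)O[C@H]1C(C)(C)O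
F2 | step 10 | [(4S,5R)-2,2-dimethyl-5-{2-[(trimethylsilyl)oxy]propan-2-yl}-1,3-dioxolan-4-yl]methyl trifluoromethanesulfonate | FC(F)(F)S(=O)(=O)OC[C@@H]1OC(C)(C)O[C@H]1C(C)(C)O[Si](C)(C)C
F3 | step 10 | {(2Z,6E)-8-[(tert-butyldiphenylsilyl)oxy]-6-methylocta-2,6-dien-2-yl}lithium | C/C([Li])=C\CC/C(C)=C/CO[Si](c1ccccc1)(c1ccccc1)C(C)(C)C
F4 | step 10 | {(2E,6E)-8-[(tert-butyldiphenylsilyl)oxy]-6-methylocta-2,6-dien-2-yl}magnesium bromide | C/C([Mg]Br)=C\CC/C(C)=C/CO[Si](c1ccccc1)(c1ccccc1)C(C)(C)C
F5 | step 10 | tert-butyl{[(2E,6E)-8-[(4S,5R)-2,2-dimethyl-5-{2-[(trimethylsilyl)oxy]propan-2-yl}-1,3-dioxolan-4-yl]-3,7-dimethylocta-2,6-dien-1-yl]oxy}diphenylsilane | C/C(=C\CO[Si](c1ccccc1)(c1ccccc1)C(C)(C)C)CC/C=C(\C)C[C@@H]1OC(C)(C)O[C@H]1C(C)(C)O[Si](C)(C)C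
F6 | step 12 | 2-[(4R,5S)-5-[(2E,6E)-8-bromo-2,6-dimethylocta-2,6-dien-1-yl]-2,2-dimethyl-1,3-dioxolan-4-yl]propan-2-ol | C/C(=C\CBr)CC/C=C(\C)C[C@@H]1OC(C)(C)O[C@H]1C(C)(C)O
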